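**Retrosynthetic overview**
1. The route rests on the single stereocentre C3 of the central pyran ring (ring C). It sits between the benzylic C4 methylene on ring A and the C2 methylene bound to O1, which is the footprint of an arylacetaldehyde α-carbon joined to the exocyclic carbon of a phenol-derived o-quinone methide.
2. Key disconnection: C3–C4 and O1–C2, leading back to ring A sulfone 9 (latent o-quinone methide 18) and ring B arylacetaldehyde 17. Their union gives lactol 21, which is then reduced, reclosed by Mitsunobu etherification and desilylated.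
3. Sulfone 9: 1,3-dimethoxybenzene, C2 lithiation/prenylation, C5 borylation/oxidation, ortho-formylation, reduction, sulfination.
4. Aldehyde 17: 2,4-dihydroxybenzaldehyde, 4-O-silylation, O-propargylation, Claisen rearrangement, methoxymethylene Wittig reaction and hydrolysis.
5. Ring order: the dimethylpyran ring on ring B first (step 8), ring C as a lactol in step 11, ring C again as the chroman ether in step 13.

Key step: step 11

Remark: the 4'-hydroxyl is carried as a triisopropylsilyl ether, chosen over the tert-butyldimethylsilyl group because it must survive DBU, 140 °C, an ylide and aqueous base; lactol 21 is expected as an anomeric mixture (trans anomer drawn); the (R)-amine is chosen from the usual steric-shielding model of diarylprolinol silyl ether enamines; isoflavan numbering is used throughout.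

**Route**

Step 1
Reactants: 1 1,3-dimethoxybenzene; 2 prenyl bromide (1-bromo-3-methylbut-2-ene)
Product: 4 1,3-dimethoxy-2-(3-methylbut-2-en-1-yl)benzene, via 2-lithio-1,3-dimethoxybenzene 3 (not isolated)
Conditions: n-BuLi, THF, 0 °C to rt; then 2, −78 °C to rt
Reagents that add atoms: n-butyllithium, [Li]CCCC (supplies the lithium of 3; no atom of it remains in 4)
Why: Directed ortho-lithiation takes place at C2 between the two methoxy groups, and the aryllithium is alkylated at the primary carbon of the allylic bromide (SN2).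

Step 2
Reactants: 4 1,3-dimethoxy-2-(3-methylbut-2-en-1-yl)benzene
Product: 6 3,5-dimethoxy-4-(3-methylbut-2-en-1-yl)phenol, via arylboronic pinacol ester 5 (not isolated)
Conditions: [Ir(OMe)(cod)]2 (1.5 mol%), 4,4'-di-tert-butyl-2,2'-bipyridine (3 mol%), B2pin2 (1.0 equiv), THF, 60 °C; then 30% H2O2, aq. NaOH, 0 °C to rt
Reagents that add atoms: bis(pinacolato)diboron, CC1(C)OB(OC1(C)C)B1OC(C)(C)C(C)(C)O1 (boryl group of 5); hydrogen peroxide, OO (phenol oxygen of 6)
Why: Sterically controlled iridium-catalysed aromatic C–H borylation should take the only ring C–H without an ortho substituent (C5), and alkaline peroxide oxidation of the C–B bond gives the phenol without touching the trisubstituted alkene.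

Step 3
Reactants: 6 3,5-dimethoxy-4-(3-methylbut-2-en-1-yl)phenol
Product: 7 6-hydroxy-2,4-dimethoxy-3-(3-methylbut-2-en-1-yl)benzaldehyde
Conditions: MgCl2, Et3N, (CH2O)n, MeCN, reflux
Reagents that add atoms: paraformaldehyde (formaldehyde unit), C=O
Why: Magnesium-mediated ortho-formylation (Casnati–Skattebøl reaction) delivers formaldehyde inside the magnesium phenoxide chelate to an ortho carbon only; the two ortho carbons are equivalent, the para carbon is blocked, and the chelated salicylaldehyde resists a second formylation.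

Step 4
Reactants: 7 6-hydroxy-2,4-dimethoxy-3-(3-methylbut-2-en-1-yl)benzaldehyde
Product: 8 2-(hydroxymethyl)-3,5-dimethoxy-4-(3-methylbut-2-en-1-yl)phenol
Conditions: NaBH4, THF/MeOH, 0 °C; pH 7 buffer work-up; used crude
Reagents that add atoms: none
Why: Borohydride reduction of the aldehyde, run cold and worked up neutral so that the very electron-rich salicyl alcohol does not ionise.

Step 5
Reactants: 8 2-(hydroxymethyl)-3,5-dimethoxy-4-(3-methylbut-2-en-1-yl)phenol
Product: 9 3,5-dimethoxy-4-(3-methylbut-2-en-1-yl)-2-[(4-methylbenzenesulfonyl)methyl]phenol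
Conditions: p-TolSO2Na (3 equiv), HCO2H/H2O, THF, 0 °C to rt
Reagents that add atoms: sodium p-toluenesulfinate, Cc1ccc(cc1)S(=O)[O-].[Na+]
Why: Mild acid ionises the 2,4,6-trioxygenated benzylic alcohol and the excess sulfinate traps the cation at sulfur (SN1-type sulfinate alkylation) to give the stable sulfone.

Step 6
Reactants: 10 2,4-dihydroxybenzaldehyde
Product: 11 2-hydroxy-4-(triisopropylsilyloxy)benzaldehyde
Conditions: TIPSCl (1.05 equiv), imidazole, CH2Cl2, 0 °C
Reagents that add atoms: chlorotriisopropylsilane, CC(C)[Si](Cl)(C(C)C)C(C)C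
Why: Selective phenol silylation goes to the 4-hydroxyl because the 2-hydroxyl is hydrogen-bonded to the aldehyde and more hindered.

Step 7
Reactants: 11 2-hydroxy-4-(triisopropylsilyloxy)benzaldehyde; 12 3-chloro-3-methylbut-1-yne
Product: 13 2-[(2-methylbut-3-yn-2-yl)oxy]-4-(triisopropylsilyloxy)benzaldehyde
Conditions: DBU, CuCl2·2H2O (1 mol%), MeCN, 0 °C
Reagents that add atoms: none
Why: Copper-catalysed propargylic etherification of the phenoxide with the tertiary propargylic chloride gives the hindered aryl 1,1-dimethylpropargyl ether at 0 °C, conditions the aryl silyl ether tolerates.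

Step 8
Reactants: 13 2-[(2-methylbut-3-yn-2-yl)oxy]-4-(triisopropylsilyloxy)benzaldehyde
Product: 15 2,2-dimethyl-5-(triisopropylsilyloxy)-2H-chromene-8-carbaldehyde, via allenyl phenol 14 (not isolated)
Conditions: o-xylene, 140 °C
Reagents that add atoms: none
Why: The aromatic propargyl Claisen rearrangement can only go to C3, the one ortho carbon bearing hydrogen, and tautomerisation to 14, 1,5-hydrogen shift and 6π-electrocyclisation then close the dimethylpyran ring.

Step 9
Reactants: 15 2,2-dimethyl-5-(triisopropylsilyloxy)-2H-chromene-8-carbaldehyde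
Product: 16 8-(2-methoxyethenyl)-2,2-dimethyl-5-(triisopropylsilyloxy)-2H-chromene (E/Z mixture)
Conditions: Ph3P(CH2OMe)Cl, NaN(SiMe3)2, THF, 0 °C to rt
Reagents that add atoms: (methoxymethyl)triphenylphosphonium chloride, COC[P+](c1ccccc1)(c1ccccc1)c1ccccc1.[Cl-]
Why: Wittig olefination with the methoxymethylene ylide gives the enol ether, whose geometry is irrelevant, and the silylamide base leaves no alkoxide to attack the silyl ether.

Step 10
Reactants: 16 8-(2-methoxyethenyl)-2,2-dimethyl-5-(triisopropylsilyloxy)-2H-chromene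
Product: 17 2-[2,2-dimethyl-5-(triisopropylsilyloxy)-2H-chromen-8-yl]acetaldehyde
Conditions: 2 M aq. HCl, THF, rt; used at once
Reagents that add atoms: water, O
Why: Acid-catalysed enol ether hydrolysis, in which C-protonation of the enol ether should be far faster than protonation of the chromene double bond and the aryl triisopropylsilyl ether is stable to dilute acid.

Step 11
Reactants: 9 3,5-dimethoxy-4-(3-methylbut-2-en-1-yl)-2-[(4-methylbenzenesulfonyl)methyl]phenol; 17 2-[2,2-dimethyl-5-(triisopropylsilyloxy)-2H-chromen-8-yl]acetaldehyde (1.5 equiv)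
Product: 21 (3R)-3-[2,2-dimethyl-5-(triisopropylsilyloxy)-2H-chromen-8-yl]-5,7-dimethoxy-6-(3-methylbut-2-en-1-yl)chroman-2-ol (lactol; anomeric mixture; trans anomer drawn), via o-quinone methide 18 (not isolated), via catalyst enamine 19 (not isolated), via hydroxy aldehyde 20 (not isolated)
Conditions: (R)-2-[diphenyl(trimethylsilyloxy)methyl]pyrrolidine (20 mol%), sat. aq. NaHCO3, CH2Cl2, 0 °C to rt
Reagents that add atoms: (R)-2-[diphenyl(trimethylsilyloxy)methyl]pyrrolidine, C[Si](C)(C)OC(c1ccccc1)(c1ccccc1)[C@H]1CCCN1 (present in enamine 19 only; released again on hydrolysis)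
Why: Bicarbonate deprotonates phenol 9 and p-toluenesulfinate is expelled to give o-quinone methide 18 at a low standing concentration, while the amine condenses with 17 to the E-enamine 19, whose β-carbon adds to the exocyclic methylene of 18 (conjugate addition that rearomatises ring A and forms C3–C4), and hydrolysis then returns the amine and gives hydroxy aldehyde 20. The closest known reaction type is the aminocatalytic Michael addition–hemiacetalisation of aldehydes with o-quinone methides generated in situ from 2-(sulfonylalkyl)phenols, a formal [4+2] annulation that gives chroman-2-ols. Ring C closes when the phenol oxygen of 20 adds to the aldehyde carbon (6-exo-trig hemiacetalisation, forming O1–C2). C3 is set by the catalyst, whose diphenyl(silyloxy)methyl group covers one face of the anti E-enamine so that 18 adds to the open face, and this model predicts 3R from the (R)-amine; C2 is an anomeric centre under thermodynamic control and is removed in step 12. The step needs only enantiofacial selectivity at the enamine, because the quinone methide terminus is an unsubstituted CH2 and the symmetric parent phenol 6 allows a single quinone methide. Capture by the enamine over self-addition of 18 is favoured by the slow two-phase release of 18 and the excess of 17, the silyl ether keeps the ring B phenol from adding to 18, and lactol formation masks the α-aryl aldehyde against epimerisation.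

Step 12
Reactants: 21 lactol (crude, anomeric mixture)
Product: 22 2-{(2R)-2-[2,2-dimethyl-5-(triisopropylsilyloxy)-2H-chromen-8-yl]-3-hydroxypropyl}-3,5-dimethoxy-4-(3-methylbut-2-en-1-yl)phenol
Conditions: NaBH4, THF/MeOH, 0 °C
Reagents that add atoms: none
Why: Borohydride reduces the ring-opened hydroxy aldehyde tautomer of the lactol, which removes the anomeric centre and the epimerisable aldehyde while leaving C3 untouched.

Step 13
Reactants: 22 phenol diol
Product: 23 (3R)-3-[2,2-dimethyl-5-(triisopropylsilyloxy)-2H-chromen-8-yl]-5,7-dimethoxy-6-(3-methylbut-2-en-1-yl)chroman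
Conditions: PPh3, DIAD, THF, 0 °C to rt
Reagents that add atoms: none
Why: Intramolecular Mitsunobu etherification, in which the phenol displaces the activated primary alcohol (6-exo-tet) to reclose ring C; C3 is not a reacting centre, so its configuration is retained.

Step 14
Reactants: 23 4'-O-triisopropylsilyl kanzonol I
Product: 24 kanzonol I
Conditions: Bu4NF, THF, 0 °C
Reagents that add atoms: none
Why: Fluoride-mediated cleavage of the aryl silyl ether, with no other fluoride-sensitive group in the molecule.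

**Compound list**
1 | 1,3-dimethoxybenzene | COc1cccc(OC)c1 | starting material
2 | prenyl bromide (1-bromo-3-methylbut-2-ene) | CC(C)=CCBr | starting material
3 | 2-lithio-1,3-dimethoxybenzene | COc1cccc(OC)c1[Li] | intermediate
4 | 1,3-dimethoxy-2-(3-methylbut-2-en-1-yl)benzene | COc1cccc(OC)c1CC=C(C)C | intermediate
5 | 2-[3,5-dimethoxy-4-(3-methylbut-2-en-1-yl)phenyl]-4,4,5,5-tetramethyl-1,3,2-dioxaborolane | COc1cc(B2OC(C)(C)C(C)(C)O2)cc(OC)c1CC=C(C)C | intermediate
6 | 3,5-dimethoxy-4-(3-methylbut-2-en-1-yl)phenol | COc1cc(O)cc(OC)c1CC=C(C)C | intermediate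
7 | 6-hydroxy-2,4-dimethoxy-3-(3-methylbut-2-en-1-yl)benzaldehyde | COc1cc(O)c(C=O)c(OC)c1CC=C(C)C | intermediate
8 | 2-(hydroxymethyl)-3,5-dimethoxy-4-(3-methylbut-2-en-1-yl)phenol | COc1cc(O)c(CO)c(OC)c1CC=C(C)C | intermediate
9 | 3,5-dimethoxy-4-(3-methylbut-2-en-1-yl)-2-[(4-methylbenzenesulfonyl)methyl]phenol | Cc1ccc(cc1)S(=O)(=O)Cc1c(O)cc(OC)c(CC=C(C)C)c1OC | intermediate
10 | 2,4-dihydroxybenzaldehyde | O=Cc1ccc(O)cc1O | starting material
11 | 2-hydroxy-4-(triisopropylsilyloxy)benzaldehyde | O=Cc1ccc(O[Si](C(C)C)(C(C)C)C(C)C)cc1O | intermediate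
12 | 3-chloro-3-methylbut-1-yne | CC(C)(Cl)C#C | starting material
13 | 2-[(2-methylbut-3-yn-2-yl)oxy]-4-(triisopropylsilyloxy)benzaldehyde | O=Cc1ccc(O[Si](C(C)C)(C(C)C)C(C)C)cc1OC(C)(C)C#C | intermediate
14 | 2-hydroxy-3-(3-methylbuta-1,2-dien-1-yl)-4-(triisopropylsilyloxy)benzaldehyde | O=Cc1ccc(O[Si](C(C)C)(C(C)C)C(C)C)c(C=C=C(C)C)c1O | intermediate
15 | 2,2-dimethyl-5-(triisopropylsilyloxy)-2H-chromene-8-carbaldehyde | O=Cc1ccc(O[Si](C(C)C)(C(C)C)C(C)C)c2c1OC(C)(C)C=C2 | intermediate
16 | 8-(2-methoxyethenyl)-2,2-dimethyl-5-(triisopropylsilyloxy)-2H-chromene (E/Z mixture) | COC=Cc1ccc(O[Si](C(C)C)(C(C)C)C(C)C)c2c1OC(C)(C)C=C2 | intermediate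
17 | 2-[2,2-dimethyl-5-(triisopropylsilyloxy)-2H-chromen-8-yl]acetaldehyde | O=CCc1ccc(O[Si](C(C)C)(C(C)C)C(C)C)c2c1OC(C)(C)C=C2 | intermediate
18 | 3,5-dimethoxy-6-methylidene-4-(3-methylbut-2-en-1-yl)cyclohexa-2,4-dien-1-one (o-quinone methide) | C=C1C(=O)C=C(OC)C(CC=C(C)C)=C1OC | intermediate
19 | (2R)-1-{(E)-2-[2,2-dimethyl-5-(triisopropylsilyloxy)-2H-chromen-8-yl]ethenyl}-2-[diphenyl(trimethylsilyloxy)methyl]pyrrolidine (catalyst enamine) | C[Si](C)(C)OC(c1ccccc1)(c1ccccc1)[C@H]1CCCN1/C=C/c1ccc(O[Si](C(C)C)(C(C)C)C(C)C)c2c1OC(C)(C)C=C2 | intermediate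
20 | (2R)-2-[2,2-dimethyl-5-(triisopropylsilyloxy)-2H-chromen-8-yl]-3-[6-hydroxy-2,4-dimethoxy-3-(3-methylbut-2-en-1-yl)phenyl]propanal | O=C[C@@H](c1ccc(O[Si](C(C)C)(C(C)C)C(C)C)c2c1OC(C)(C)C=C2)Cc1c(O)cc(OC)c(CC=C(C)C)c1OC | intermediate
21 | (2S,3R)-3-[2,2-dimethyl-5-(triisopropylsilyloxy)-2H-chromen-8-yl]-5,7-dimethoxy-6-(3-methylbut-2-en-1-yl)chroman-2-ol (trans anomer drawn; carried on as the anomeric mixture) | COc1cc2c(c(OC)c1CC=C(C)C)C[C@H](c1ccc(O[Si](C(C)C)(C(C)C)C(C)C)c3c1OC(C)(C)C=C3)[C@@H](O)O2 | intermediate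
22 | 2-{(2R)-2-[2,2-dimethyl-5-(triisopropylsilyloxy)-2H-chromen-8-yl]-3-hydroxypropyl}-3,5-dimethoxy-4-(3-methylbut-2-en-1-yl)phenol | COc1cc(O)c(C[C@H](c2ccc(O[Si](C(C)C)(C(C)C)C(C)C)c3c2OC(C)(C)C=C3)CO)c(OC)c1CC=C(C)C | intermediate
23 | (3R)-3-[2,2-dimethyl-5-(triisopropylsilyloxy)-2H-chromen-8-yl]-5,7-dimethoxy-6-(3-methylbut-2-en-1-yl)chroman | COc1cc2c(c(OC)c1CC=C(C)C)C[C@H](c1ccc(O[Si](C(C)C)(C(C)C)C(C)C)c3c1OC(C)(C)C=C3)CO2 | intermediate
24 | kanzonol I, 8-[(3R)-5,7-dimethoxy-6-(3-methylbut-2-en-1-yl)chroman-3-yl]-2,2-dimethyl-2H-chromen-5-ol | COc1cc2c(c(OC)c1CC=C(C)C)C[C@H](c1ccc(O)c3c1OC(C)(C)C=C3)CO2 | target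

**Totals**
Total step count: 14.
Longest linear sequence: 9 steps (steps 1–5 or steps 6–10, followed by steps 11–14).

**Steps most likely to fail**

1. Step 11. The unsubstituted quinone methide may add to itself, or be attacked by the free ortho carbon of a second phenol molecule, faster than the enamine captures it. Facial selectivity, or slow epimerisation through the open aldehyde, may also lower the enantiomeric purity.
Fallback: an auxiliary-controlled enolate alkylation (Evans alkylation) that uses no quinone methide. It sets out from aldehyde 17, takes the ring A partner from aldehyde 7, and returns at diol 22. Aldehyde 17 is oxidised (NaClO2, NaH2PO4, 2-methylbut-2-ene, t-BuOH/H2O; Pinnick oxidation) to [2,2-dimethyl-5-(triisopropylsilyloxy)-2H-chromen-8-yl]acetic acid F1. This acid is coupled (PivCl, Et3N, LiCl, THF) with (R)-4-benzyloxazolidin-2-one to give (4R)-4-benzyl-3-{[2,2-dimethyl-5-(triisopropylsilyloxy)-2H-chromen-8-yl]acetyl}oxazolidin-2-one F2. Separately, 7 is O-allylated (allyl bromide, K2CO3, DMF) to 6-(allyloxy)-2,4-dimethoxy-3-(3-methylbut-2-en-1-yl)benzaldehyde F3. Reduction (NaBH4, MeOH, 0 °C) gives [6-(allyloxy)-2,4-dimethoxy-3-(3-methylbut-2-en-1-yl)phenyl]methanol F4. This is converted cold (PBr3, Et2O, −20 °C) into 1-(allyloxy)-2-(bromomethyl)-3,5-dimethoxy-4-(3-methylbut-2-en-1-yl)benzene F5, which is used at once. F2 is deprotonated (NaN(SiMe3)2, THF, −78 °C) and alkylated with F5 on the enolate face away from the benzyl group of the auxiliary, which should give the (2R)-configured alkylated imide F6. LiBH4 (THF, H2O, 0 °C) removes the auxiliary and gives (2R)-3-[6-(allyloxy)-2,4-dimethoxy-3-(3-methylbut-2-en-1-yl)phenyl]-2-[2,2-dimethyl-5-(triisopropylsilyloxy)-2H-chromen-8-yl]propan-1-ol F7. Pd(PPh3)4 with morpholine (THF, rt) then removes the allyl group to give diol 22.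

2. Step 2. The pinacolborane released may hydroborate the prenyl double bond under iridium catalysis, or borylation may occur at its allylic positions, in competition with aromatic C–H borylation.
Fallback: the phenol oxygen is installed before the alkene is present. It sets out from 1 and returns at phenol 6. Compound 1 is borylated and oxidised under the conditions of step 2, through 2-(3,5-dimethoxyphenyl)-4,4,5,5-tetramethyl-1,3,2-dioxaborolane F8, to 3,5-dimethoxyphenol F9 (also an article of commerce). Silylation (TIPSCl, imidazole, CH2Cl2) gives (3,5-dimethoxyphenoxy)triisopropylsilane F10. n-BuLi (THF, 0 °C) should lithiate the carbon between the two methoxy groups, because the bulky silyl ether does not direct, to give [2,6-dimethoxy-4-(triisopropylsilyloxy)phenyl]lithium F11. Alkylation with prenyl bromide 2 gives [3,5-dimethoxy-4-(3-methylbut-2-en-1-yl)phenoxy]triisopropylsilane F12, and Bu4NF (THF) gives 6.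

3. Step 5. The benzylic cation may be intercepted by the free ortho carbon of a second molecule (diarylmethane formation) faster than by sulfinate, alcohol 8 may already ionise during its preparation, or the acid may hydrate the prenyl group.
Fallback: the sulfone is made through an amine leaving group under non-acidic conditions. It sets out from phenol 6, bypasses steps 3 to 5 and returns at sulfone 9. Mannich aminomethylation of 6 (aq. Me2NH, aq. CH2O, EtOH, rt) gives 2-[(dimethylamino)methyl]-3,5-dimethoxy-4-(3-methylbut-2-en-1-yl)phenol F13. MeI (acetone, rt) gives [2-hydroxy-4,6-dimethoxy-3-(3-methylbut-2-en-1-yl)benzyl]trimethylammonium iodide F14. Warming F14 with excess p-TolSO2Na (MeCN/H2O, 60 °C) expels trimethylamine, and the sulfinate takes up the benzylic carbon to give 9.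

**Further compounds**
F1 | step 11 | [2,2-dimethyl-5-(triisopropylsilyloxy)-2H-chromen-8-yl]acetic acid | OC(=O)Cc1ccc(O[Si](C(C)C)(C(C)C)C(C)C)c2c1OC(C)(C)C=C2
F2 | step 11 | (4R)-4-benzyl-3-{[2,2-dimethyl-5-(triisopropylsilyloxy)-2H-chromen-8-yl]acetyl}oxazolidin-2-one | O=C(Cc1ccc(O[Si](C(C)C)(C(C)C)C(C)C)c2c1OC(C)(C)C=C2)N1[C@H](Cc2ccccc2)COC1=O
F3 | step 11 | 6-(allyloxy)-2,4-dimethoxy-3-(3-methylbut-2-en-1-yl)benzaldehyde | COc1cc(OCC=C)c(C=O)c(OC)c1CC=C(C)C
F4 | step 11 | [6-(allyloxy)-2,4-dimethoxy-3-(3-methylbut-2-en-1-yl)phenyl]methanol | COc1cc(OCC=C)c(CO)c(OC)c1CC=C(C)C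
F5 | step 11 | 1-(allyloxy)-2-(bromomethyl)-3,5-dimethoxy-4-(3-methylbut-2-en-1-yl)benzene | COc1cc(OCC=C)c(CBr)c(OC)c1CC=C(C)C
F6 | step 11 | (4R)-3-{(2R)-3-[6-(allyloxy)-2,4-dimethoxy-3-(3-methylbut-2-en-1-yl)phenyl]-2-[2,2-dimethyl-5-(triisopropylsilyloxy)-2H-chromen-8-yl]propanoyl}-4-benzyloxazolidin-2-one | O=C([C@@H](c1ccc(O[Si](C(C)C)(C(C)C)C(C)C)c2c1OC(C)(C)C=C2)Cc1c(OCC=C)cc(OC)c(CC=C(C)C)c1OC)N1[C@H](Cc2ccccc2)COC1=O
F7 | step 11 | (2R)-3-[6-(allyloxy)-2,4-dimethoxy-3-(3-methylbut-2-en-1-yl)phenyl]-2-[2,2-dimethyl-5-(triisopropylsilyloxy)-2H-chromen-8-yl]propan-1-ol | COc1cc(OCC=C)c(C[C@H](c2ccc(O[Si](C(C)C)(C(C)C)C(C)C)c3c2OC(C)(C)C=C3)CO)c(OC)c1CC=C(C)C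
F8 | step 2 | 2-(3,5-dimethoxyphenyl)-4,4,5,5-tetramethyl-1,3,2-dioxaborolane | COc1cc(OC)cc(c1)B1OC(C)(C)C(C)(C)O1
F9 | step 2 | 3,5-dimethoxyphenol | COc1cc(O)cc(OC)c1
F10 | step 2 | (3,5-dimethoxyphenoxy)triisopropylsilane | COc1cc(O[Si](C(C)C)(C(C)C)C(C)C)cc(OC)c1
F11 | step 2 | [2,6-dimethoxy-4-(triisopropylsilyloxy)phenyl]lithium | COc1cc(O[Si](C(C)C)(C(C)C)C(C)C)cc(OC)c1[Li]
F12 | step 2 | [3,5-dimethoxy-4-(3-methylbut-2-en-1-yl)phenoxy]triisopropylsilane | COc1cc(O[Si](C(C)C)(C(C)C)C(C)C)cc(OC)c1CC=C(C)C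
F13 | step 5 | 2-[(dimethylamino)methyl]-3,5-dimethoxy-4-(3-methylbut-2-en-1-yl)phenol | CN(C)Cc1c(O)cc(OC)c(CC=C(C)C)c1OC
F14 | step 5 | [2-hydroxy-4,6-dimethoxy-3-(3-methylbut-2-en-1-yl)benzyl]trimethylammonium iodide | C[N+](C)(C)Cc1c(O)cc(OC)c(CC=C(C)C)c1OC.[I-]
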